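# Proposed total synthesis of CNP0263491.3 (compound 35)

## The problem

Compound 35 is a C27 furanoid apo-carotenoid. With the ring CMe2 as C1, the carbinol as C3, the O-bearing C(CH3) as C5, the ring alkene as C6=C7, the O-bearing CH as C8 and the chain running from C9 to C10', a 2,5-dihydrofuran (O1, C5, C6, C7, C8) is fused along C5–C6 to a cyclohexane (C1 to C6), and C8 carries a hexaene that ends in a primary allylic alcohol. Three stereocentres must be set, C3 (S), C5 (R) and C8 (S): C4 is trans to C9 across the ring oxygen, and the C3 hydroxyl is cis to the C5 methyl group, which makes it the axial, more hindered alcohol. Only C8 has to come from a chiral reagent: it lies 1,3 to C5 across oxygen and can relay to it, and C5, because ring fusion holds its methyl group axial, can screen one face of a C3 ketone. The chain has one Z alkene (C9=C10, trisubstituted) beside five E alkenes, so C9=C10 must be made stereospecifically and the chain joined at a bond whose formation leaves it alone. Once C6=C7 and the chain are in place the C8–O bond is allylic on both sides and is ionised by acid (epimerisation at C8, ring opening); the polyene does not tolerate light, oxygen or acid, and any C3 ketone is a β-alkoxy ketone that base can open by retro-oxa-Michael reaction. The feature that opens the route is C5, a tetrasubstituted ether carbon whose C4 arm is a CH2 group, 1,3 across O1 from C8 and next to C6: read with C6 as a ketone this is a 2-allyl-2-methyloxolan-3-one, the product of an oxonium ylide [2,3]-shift. Because C1 and C5 bear no hydrogen, that ketone can later only be turned into C6=C7.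

## Retrosynthesis

**Chain.** The allylic alcohol of 35 is taken back to the ethyl ester 34, and 34 is cut at C11=C12 into the allylic tributylphosphonium salt 30 (ylide 33) and the aldehyde ester 32. Compound 32 is one stabilised Wittig reaction, which adds C11' and C10', away from the commercial C10 dialdehyde 31. C11=C12 is preferred to its neighbours because it is the only chain alkene whose cut leaves the 9Z unit inside a small fragment, where it can be made from an alkyne. A cut at C9=C10 would ask a ketone olefination for Z selectivity, and cuts further out need long polyenyl phosphorus reagents whose own double bonds scramble on deprotonation. Phosphorus on the bicycle lets 31 be used after a single step. The forward reaction must be E-selective, must not isomerise C9=C10 and must tolerate the free C3 hydroxyl.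

**Oxidation levels at C11 and C3.** Salt 30 comes from bromide 29, and 29 from diol 28, by exchange at the primary allylic carbon. Diol 28 is the double reduction product of keto ester 26 (through hydroxy ester 27). At C3 the bond cut is C–H: a C3 ketone is attacked from the equatorial direction because the axial methyl groups on C1 and C5 close the axial path, and this gives the hindered axial alcohol that direct oxygenation of an alkene would not. Ketone 26 goes back through alcohol 25 to alkene 23 (C2=C3) by hydroboration, with boron on C3, the carbon remote from the quaternary C1. The forward steps must leave the enoate and C6=C7 alone.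

**C9=C10.** Enoate 23 is cut at C9–CH3 to ynoate 21, which is cut at C10–C11 to the terminal alkyne 19 and then to the silyl alkyne 18. Syn-addition of a methylcopper reagent across the ynoate puts C8 and C11 cis by mechanism. The neighbouring options are weaker: a Z-selective olefination of a C9 methyl ketone is unreliable, and carbometalation of the terminal alkyne would give the E isomer. The precursor carries only an alkyne on C8, a linear and inert group that can pass through the whole core synthesis.

**Carbocycle.** The cyclohexene of 18 is opened at C2=C3 (ring-closing metathesis) to triene 17. Its C6=C7 comes from dehydration of carbinol 16, and 16 is cut at C1–C6 into ketone 15 and a prenyl nucleophile that attacks through its γ-carbon. These cuts use the allyl group that the key step leaves on C5 as C4 and C3, and they bring C1 with both methyl groups and C2 in one reagent. Closing the ring at C1–C6 or C1–C2 instead would need functional groups on a carbon that ends as a bare CMe2. Ketone 15 is monocyclic with two stereocentres. The forward steps need γ-selective addition to a hindered ketone, elimination without cationic rearrangement, and metathesis onto a vinyl group next to a quaternary carbon.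

**Key disconnection.** Oxolanone 15 is cut at C5–O1 and C4–C5 back to the acyclic diazoketone 12: a copper carbenoid at C5 is trapped by the ether oxygen on C8 and the O-allyl group moves to C5. Compared with enolate alkylation or etherification of a tertiary alcohol, this cut forms the tetrasubstituted ether carbon and the ring in one step and lets C8 control C5 through the configuration at oxygen. Alkylating an oxolanone enolate with the methyl group last would place it trans to the C8 substituent, the wrong relation. Diazoketone 12 has a single stereocentre. The forward reaction must prefer ylide formation to 1,2-hydride shift from the C5 methyl and to attack on the alkyne, and must deliver the allyl group trans to the alkynyl group. The descriptors (5S) in 12 and (2R,5S) in 15 correspond to 8S and 5R of 35.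

**Diazoketone.** Compound 12 is cut at C5–C6 into acid 10 (as acid chloride 11) and a diazoalkane that brings C5 with its methyl group. Unlike diazo transfer to an ethyl ketone, this leaves no question of which α-carbon receives the diazo group. Acid 10 comes from ester 9, the O-allyl ether of β-hydroxy ester 8. The allylation must be acid-catalysed, since an alkoxide would undergo retro-aldol cleavage. Ester 8 comes from β-keto ester 7 by asymmetric transfer hydrogenation, which sets C8. Keto ester 7 is cut at C7–C8 into acid 3 (as chloride 5) and the malonate half-ester salt 4, and 3 is the carboxylation product of alkyne 1 (through acetylide 2).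

## Roads not taken

**Alternative 1:** The cut is C3–C4 together with C5–O1, which opens both rings of the C1–C11 fragment to the acyclic dienal A2.
- **Forward step:** A confined chiral imidodiphosphorimidate acid activates the C3 aldehyde and C4 of the 1,3-diene attacks it (cyclohexane ring). The tertiary allylic cation at C5 is captured by the silyl ether oxygen on C8 (dihydrofuran ring), and the triethylsilyl group ends on the C3 oxygen, giving A1.
- **Merits:** Two rings and the C5 centre form in one catalytic step, with the 9Z allylic ether and the C8 oxygen already in place. The core would need far fewer operations than steps 8 to 16 of the chosen route.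
- **Weak points:** The catalyst has to set C3 and C5 in the presence of the C8 centre, and C3 arises epimeric by design, so two further steps invert it. The C5 cation is delocalised to C7, so capture at the wrong terminus or proton loss competes. A silyl ether as terminating nucleophile with silyl transfer has no close precedent in this substrate class, so the step would have to be developed. A2 itself contains a stereodefined trisubstituted C6=C7 in a cross-conjugated diene, the 9Z alkene and the C8 carbinol, and is not short to make.
- **Comparison:** In step count Alternative 1 is better if the cascade works. The chosen plan offers instead that each step is a known reaction type and that C8, C5 and C3 are each set by a separate, understood control element.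

**Alternative 2:** The cut is both C–O bonds of the dihydrofuran, back to the 3-silyloxy (9Z)-dienoate A4 with an intact cyclohexene.
- **Forward step:** Sensitised singlet oxygen adds across C5 and C8 of the C5=C6–C7=C8 diene to a 5,8-endoperoxide, and a triarylphosphine removes one oxygen with closure of O–C8. This gives A3, the silyl ether and ethyl ester analogue of compound 27.
- **Merits:** The carbocycle and C3 come from ionone-type building blocks, no carbenoid or metathesis is needed, and both C–O bonds form in one pot. This is clearly the shortest road; it would replace steps 1 to 16 by perhaps half as many.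
- **Weak points:** Oxygen must add anti to a silyloxy group that is 1,3-remote from C5, which is only a modest bias. The C8 configuration depends on how the phosphine-activated peroxide closes at an allylic carbon (direct displacement, allylic displacement or ionisation), and furanoid oxides made this way tend to form as C8 epimers. Ene reactions at C4–H and at the C5 methyl, and addition to the C7=C8–C9=C10 diene, compete.
- **Comparison:** Alternative 2 is superior in step economy. The chosen plan accepts roughly twice the length in exchange for C5 and C8 being formed in a defined relation (C8 by catalyst, C5 from C8), not separated as diastereomers of an acid- and light-sensitive compound.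

**Alternative 3:** The cut is O1–C8 and the C8–H bond, back to the enyne diol A6 (hydroxyls on C5 and C6, alkyne C7≡C8).
- **Forward step:** With (Ph3P)AuNTf2, a chiral binaphthyl hydrogen phosphate and a dihydropyridine hydride donor, the C5 hydroxyl adds to C8 of the gold-activated alkyne, the C6 hydroxyl ionises, and hydride is delivered to C8 of the resulting oxocarbenium ion to give A5.
- **Merits:** A6 is assembled convergently from a (Z)-enyne acetylide and a hydroxy ketone, so the 9Z alkene comes from a stable enyne. One step closes the ring, creates C6=C7 and sets C8.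
- **Weak points:** C8 is set by catalyst control on a cation delocalised over C6, C8 and C10, next to the C5 and C3 centres (matched or mismatched), and hydride may also arrive at C10 or C6. The C5 tertiary carbinol must be made enantioselectively beforehand with no relay from another centre. The three-catalyst step is not established for this kind of cation.
- **Comparison:** Alternative 3 is shorter and more convergent. The chosen plan offers instead a first stereocentre from a widely used transfer hydrogenation and a diastereoselective key step of known type.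

Key step: step 7

Assumption: compounds 16 and 25 are formed and used as mixtures of epimers at C6 and C3 respectively, because each of these carbons becomes sp2 in the following step; they are left undefined in name and SMILES.

## Route

Step 1
Reactants: 1 ethynyltri(propan-2-yl)silane [(triisopropylsilyl)acetylene]
Product: 3 3-(triisopropylsilyl)prop-2-ynoic acid, via lithium (triisopropylsilyl)acetylide 2 (not isolated)
Conditions: n-BuLi, THF, −78 °C; CO2; aq. HCl
Reagents that add atoms: carbon dioxide, O=C=O
Why: Deprotonation of the terminal alkyne and carboxylation of the acetylide is the standard entry to silylpropiolic acids; the silyl group is inert to both operations.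

Step 2
Reactants: 3 3-(triisopropylsilyl)prop-2-ynoic acid; 4 ethyl potassium malonate
Product: 7 ethyl 3-oxo-5-(triisopropylsilyl)pent-4-ynoate, via 3-(triisopropylsilyl)prop-2-ynoyl chloride 5 (not isolated), via acylmalonate half-ester 6 (not isolated)
Conditions: (COCl)2, DMF (cat.), CH2Cl2, 0 → 25 °C, concentrate; add to 4/MgCl2/Et3N in MeCN, 0 → 25 °C; aq. HCl
Reagents that add atoms: none
Why: C-acylation of the magnesium enolate of a malonate half-ester by an acid chloride, followed by decarboxylation on acidic work-up, gives β-keto esters without self-condensation; the bulky silyl group keeps amine and chloride off the β-carbon of the ynoyl chloride.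

Step 3
Reactants: 7 ethyl 3-oxo-5-(triisopropylsilyl)pent-4-ynoate
Product: 8 ethyl (3S)-3-hydroxy-5-(triisopropylsilyl)pent-4-ynoate
Conditions: RuCl(p-cymene)[(S,S)-TsDPEN] (1 mol%), i-PrOH, 25 °C
Reagents that add atoms: none
Why: Noyori asymmetric transfer hydrogenation; alkynyl ketones are privileged substrates because the alkyne takes the place of the aryl group in the CH/π-organised transition state, and the (S,S)-ligand should deliver hydride to the face that gives the (S)-carbinol, the future C8.

Step 4
Reactants: 8 ethyl (3S)-3-hydroxy-5-(triisopropylsilyl)pent-4-ynoate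
Product: 9 ethyl (3S)-3-(prop-2-en-1-yloxy)-5-(triisopropylsilyl)pent-4-ynoate
Conditions: CH2=CHCH2OC(=NH)CCl3, TfOH (10 mol%), CH2Cl2/cyclohexane, 0 → 25 °C
Reagents that add atoms: allyl 2,2,2-trichloroacetimidate, C=CCOC(=N)C(Cl)(Cl)Cl
Why: Acid-catalysed O-alkylation with a trichloroacetimidate avoids the alkoxide that would trigger retro-aldol cleavage or β-elimination of a β-hydroxy ester; the C–O bond at the stereocentre is not touched, so the configuration is kept.

Step 5
Reactants: 9 ethyl (3S)-3-(prop-2-en-1-yloxy)-5-(triisopropylsilyl)pent-4-ynoate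
Product: 10 (3S)-3-(prop-2-en-1-yloxy)-5-(triisopropylsilyl)pent-4-ynoic acid
Conditions: LiOH, THF/MeOH/H2O, 0 → 25 °C; aq. HCl to pH 3
Reagents that add atoms: lithium hydroxide, [Li+].[OH-]
Why: Saponification; hydroxide attack at the ester carbonyl at 0 °C should be faster than α-deprotonation, so β-elimination of the allyloxy group should stay minor, and the hindered silylalkyne resists aqueous base.

Step 6
Reactants: 10 (3S)-3-(prop-2-en-1-yloxy)-5-(triisopropylsilyl)pent-4-ynoic acid
Product: 12 (5S)-2-diazo-5-(prop-2-en-1-yloxy)-7-(triisopropylsilyl)hept-6-yn-3-one, via acid chloride 11 (not isolated)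
Conditions: (COCl)2, DMF (cat.), CH2Cl2, 0 → 25 °C, concentrate; CH3CHN2 (3 equiv, ethereal, prepared separately), Et2O, −20 → 0 °C
Reagents that add atoms: diazoethane, CC=[N+]=[N-]
Why: Acylation of a diazoalkane by an acid chloride (the first stage of an Arndt–Eistert sequence) gives the 2-diazo-3-ketone directly, a second equivalent of diazoethane taking up HCl; the position of the diazo group is fixed by the bond formed.

Step 7
Reactants: 12 (5S)-2-diazo-5-(prop-2-en-1-yloxy)-7-(triisopropylsilyl)hept-6-yn-3-one
Product: 15 (2R,5S)-2-methyl-2-(prop-2-en-1-yl)-5-[(triisopropylsilyl)ethynyl]oxolan-3-one, via copper carbenoid 13 (not isolated), via oxonium ylide 14 (not isolated)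
Conditions: Cu(acac)2 (10 mol%), THF, reflux, slow addition of 12
Reagents that add atoms: none
Why: Cu(acac)2 (copper bis(acetylacetonate), divalent copper) decomposes 12 with loss of N2 to the electrophilic copper carbenoid 13 at C5. A lone pair of the ether oxygen on C8 adds to the carbenoid carbon, which closes the five-membered ring O1–C5–C6–C7–C8 (formally a 5-exo closure onto the C=Cu bond) and gives oxonium ylide 14. The allyl group then moves from oxygen to C5 by a concerted [2,3]-sigmatropic shift through a five-membered envelope transition state, forming C4–C5 with allylic transposition. The closest known reaction type is the copper-catalysed oxonium ylide formation and [2,3]-rearrangement of allyl ethers of diazoketones to 2,5-trans oxolan-3-ones; a methyl group on the carbenoid carbon is the less common variant. C5 is the only new stereocentre and is controlled by C8: in 14 the allyl group on the pyramidal oxygen sits trans to the alkynyl group on the adjacent C8 and is delivered suprafacially to the same face of C5, so C4 ends trans to C9 and the methyl cis. The step needs chemoselectivity for ylide formation over 1,2-hydride shift from the C5 methyl, C–H insertion and addition to the alkyne; the 1,3-placement of oxygen and carbenoid carbon, the poorly hydridic methyl C–H bonds, the copper catalyst and slow addition favour the ylide, and the bulky silyl group shields the alkyne. With allyl as the migrating group the [2,3]-shift should outrun the [1,2]-shift.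

Step 8
Reactants: 15 (2R,5S)-2-methyl-2-(prop-2-en-1-yl)-5-[(triisopropylsilyl)ethynyl]oxolan-3-one
Product: 16 (2R,5S)-2-methyl-3-(2-methylbut-3-en-2-yl)-2-(prop-2-en-1-yl)-5-[(triisopropylsilyl)ethynyl]oxolan-3-ol (both C3 epimers)
Conditions: (CH3)2C=CHCH2MgCl, THF, −78 °C; aq. NH4Cl at −78 °C
Reagents that add atoms: 3-methylbut-2-en-1-ylmagnesium chloride (prenylmagnesium chloride), CC(C)=CC[Mg]Cl
Why: Allylic Grignard reagents add to ketones through a six-membered cyclic transition state at their γ-carbon, so C1 with both methyl groups and C2 as a vinyl group is attached to C6; low temperature and a cold quench keep the kinetic γ-adduct and limit enolisation toward C7. The new carbinol centre is not controlled and is removed in step 9.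

Step 9
Reactants: 16 (2R,5S)-2-methyl-3-(2-methylbut-3-en-2-yl)-2-(prop-2-en-1-yl)-5-[(triisopropylsilyl)ethynyl]oxolan-3-ol
Product: 17 (2R,5S)-2-methyl-3-(2-methylbut-3-en-2-yl)-2-(prop-2-en-1-yl)-5-[(triisopropylsilyl)ethynyl]-2,5-dihydrofuran
Conditions: SOCl2, pyridine, CH2Cl2, −30 → 0 °C
Reagents that add atoms: none
Why: Dehydration of a tertiary alcohol by O-sulfinylation and pyridine-induced E2-type elimination; C1 and C5 carry no hydrogen, so only C6=C7 can form, and the oxygen on C5 disfavours ionisation at C6, which should keep 1,2-shifts in check.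

Step 10
Reactants: 17 (2R,5S)-2-methyl-3-(2-methylbut-3-en-2-yl)-2-(prop-2-en-1-yl)-5-[(triisopropylsilyl)ethynyl]-2,5-dihydrofuran
Product: 18 (2S,7aR)-4,4,7a-trimethyl-2-[(triisopropylsilyl)ethynyl]-2,4,7,7a-tetrahydro-1-benzofuran
Conditions: second-generation Grubbs catalyst (H2IMes)(PCy3)Cl2Ru=CHPh (5 mol%), CH2Cl2 (0.01 M), 40 °C
Reagents that add atoms: none
Why: Ring-closing metathesis; the catalyst loads on the unhindered allyl group and closes onto the vinyl group next to C1, forming the six-membered ring with C2=C3 and releasing ethene. The trisubstituted C6=C7 and the silyl alkyne, which sits trans to the allyl arm, should not be engaged.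

Step 11
Reactants: 18 (2S,7aR)-4,4,7a-trimethyl-2-[(triisopropylsilyl)ethynyl]-2,4,7,7a-tetrahydro-1-benzofuran
Product: 19 (2S,7aR)-2-ethynyl-4,4,7a-trimethyl-2,4,7,7a-tetrahydro-1-benzofuran
Conditions: Bu4NF, THF, 0 °C
Reagents that add atoms: none
Why: Fluoride-induced protodesilylation of an alkynylsilane; no other silicon group or base-labile group is present.

Step 12
Reactants: 19 (2S,7aR)-2-ethynyl-4,4,7a-trimethyl-2,4,7,7a-tetrahydro-1-benzofuran
Product: 21 methyl 3-[(2S,7aR)-4,4,7a-trimethyl-2,4,7,7a-tetrahydro-1-benzofuran-2-yl]prop-2-ynoate, via lithium acetylide 20 (not isolated)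
Conditions: n-BuLi (1.05 equiv), THF, −78 °C; ClCO2Me, −78 → −20 °C
Reagents that add atoms: methyl chloroformate, COC(=O)Cl
Why: Acetylide formation and C-acylation with a chloroformate; the alkyne C–H is by far the most acidic site, so C8 should not be deprotonated by one equivalent of base at −78 °C.

Step 13
Reactants: 21 methyl 3-[(2S,7aR)-4,4,7a-trimethyl-2,4,7,7a-tetrahydro-1-benzofuran-2-yl]prop-2-ynoate
Product: 23 methyl (2Z)-3-[(2S,7aR)-4,4,7a-trimethyl-2,4,7,7a-tetrahydro-1-benzofuran-2-yl]but-2-enoate, via alkenyl(methyl)cuprate 22 (not isolated)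
Conditions: Me2CuLi (from CuI and 2 MeLi), THF, −78 °C; MeOH then aq. NH4Cl at −78 °C
Reagents that add atoms: lithium dimethylcuprate, [Li+].C[Cu-]C
Why: Conjugate addition of a Gilman cuprate to an ynoate is a syn-carbocupration, and protonation of the alkenylcopper at −78 °C with retention puts CH3 and H cis, hence C8 cis to C11 (the 9Z alkene). The ether oxygen on the γ-carbon is a poor leaving group, so allene formation by allylic displacement is not expected.

Step 14
Reactants: 23 methyl (2Z)-3-[(2S,7aR)-4,4,7a-trimethyl-2,4,7,7a-tetrahydro-1-benzofuran-2-yl]but-2-enoate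
Product: 25 methyl (2Z)-3-[(2S,7aR)-6-hydroxy-4,4,7a-trimethyl-2,4,5,6,7,7a-hexahydro-1-benzofuran-2-yl]but-2-enoate (mixture of C6 epimers), via B-alkyl-9-borabicyclo[3.3.1]nonane 24 (not isolated)
Conditions: 9-BBN, THF, 60 °C; then 30% H2O2, aq. NaOAc, 0 → 25 °C
Reagents that add atoms: hydrogen peroxide, OO
Why: Hydroboration–oxidation; 9-BBN should put boron on C3, the alkene carbon remote from the quaternary C1, and is too bulky for the trisubstituted C6=C7 between two quaternary carbons and unreactive toward the electron-poor enoate; acetate-buffered peroxide spares the methyl ester. The C3 configuration (expected mainly trans to the C5 methyl) does not matter because step 15 removes it.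

Step 15
Reactants: 25 methyl (2Z)-3-[(2S,7aR)-6-hydroxy-4,4,7a-trimethyl-2,4,5,6,7,7a-hexahydro-1-benzofuran-2-yl]but-2-enoate
Product: 26 methyl (2Z)-3-[(2S,7aR)-4,4,7a-trimethyl-6-oxo-2,4,5,6,7,7a-hexahydro-1-benzofuran-2-yl]but-2-enoate
Conditions: Dess–Martin periodinane, CH2Cl2, 0 → 25 °C
Reagents that add atoms: none
Why: Dess–Martin oxidation of a secondary alcohol under near-neutral conditions converges both epimers to one ketone and avoids the base that would open the β-alkoxy ketone by retro-oxa-Michael reaction.

Step 16
Reactants: 26 methyl (2Z)-3-[(2S,7aR)-4,4,7a-trimethyl-6-oxo-2,4,5,6,7,7a-hexahydro-1-benzofuran-2-yl]but-2-enoate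
Product: 28 (2S,6S,7aR)-2-[(2Z)-4-hydroxybut-2-en-2-yl]-4,4,7a-trimethyl-2,4,5,6,7,7a-hexahydro-1-benzofuran-6-ol, via hydroxy ester 27 (not isolated)
Conditions: LiBH(s-Bu)3, THF, −78 °C; then i-Bu2AlH, −78 → −20 °C; aq. KNaC4H4O6
Reagents that add atoms: none
Why: Substrate-controlled ketone reduction followed in the same flask by 1,2-reduction of the ester. Ring fusion holds O1 equatorial and the C5 methyl axial, so the axial methyl groups on C1 and C5 block axial approach to C3, and the bulky borohydride attacks equatorially to give the axial (3S)-alcohol, cis to the C5 methyl. The β,β-disubstituted enoate should resist conjugate reduction and is then reduced by i-Bu2AlH to the Z allylic alcohol.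

Step 17
Reactants: 28 (2S,6S,7aR)-2-[(2Z)-4-hydroxybut-2-en-2-yl]-4,4,7a-trimethyl-2,4,5,6,7,7a-hexahydro-1-benzofuran-6-ol
Product: 29 (2S,6S,7aR)-2-[(2Z)-4-bromobut-2-en-2-yl]-4,4,7a-trimethyl-2,4,5,6,7,7a-hexahydro-1-benzofuran-6-ol
Conditions: CBr4, PPh3, 2,6-lutidine, CH2Cl2, −30 → 0 °C
Reagents that add atoms: carbon tetrabromide, BrC(Br)(Br)Br
Why: Appel bromination; the primary allylic alcohol should react far faster than the axial secondary alcohol flanked by two syn-axial methyl groups, and the buffered, acid-free medium protects the C8–O bond and the Z alkene.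

Step 18
Reactants: 29 (2S,6S,7aR)-2-[(2Z)-4-bromobut-2-en-2-yl]-4,4,7a-trimethyl-2,4,5,6,7,7a-hexahydro-1-benzofuran-6-ol
Product: 30 tributyl{(2Z)-3-[(2S,6S,7aR)-6-hydroxy-4,4,7a-trimethyl-2,4,5,6,7,7a-hexahydro-1-benzofuran-2-yl]but-2-en-1-yl}phosphonium bromide
Conditions: PBu3, MeCN, 0 → 25 °C
Reagents that add atoms: tributylphosphine, CCCCP(CCCC)CCCC
Why: SN2 quaternisation of a primary allylic bromide by a trialkylphosphine proceeds at room temperature without acid or heat, so neither the Z alkene nor the allylic ether is put at risk.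

Step 19
Reactants: 31 (2E,4E,6E)-2,7-dimethylocta-2,4,6-trienedial
Product: 32 ethyl (2E,4E,6E,8E)-4,9-dimethyl-10-oxodeca-2,4,6,8-tetraenoate
Conditions: Ph3P=CHCO2Et (1 equiv), 31 (3 equiv), CH2Cl2, 0 → 25 °C
Reagents that add atoms: ethyl (triphenyl-λ5-phosphanylidene)acetate, CCOC(=O)C=P(c1ccccc1)(c1ccccc1)c1ccccc1
Why: Wittig reaction of a stabilised ylide, which is E-selective; an excess of the symmetrical dialdehyde keeps olefination to one end, and unreacted 31 is recovered.

Step 20
Reactants: 30 tributyl{(2Z)-3-[(2S,6S,7aR)-6-hydroxy-4,4,7a-trimethyl-2,4,5,6,7,7a-hexahydro-1-benzofuran-2-yl]but-2-en-1-yl}phosphonium bromide; 32 ethyl (2E,4E,6E,8E)-4,9-dimethyl-10-oxodeca-2,4,6,8-tetraenoate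
Product: 34 ethyl (2E,4E,6E,8E,10E,12Z)-13-[(2S,6S,7aR)-6-hydroxy-4,4,7a-trimethyl-2,4,5,6,7,7a-hexahydro-1-benzofuran-2-yl]-4,9-dimethyltetradeca-2,4,6,8,10,12-hexaenoate, via phosphorus ylide 33 (not isolated)
Conditions: LiN(SiMe3)2 (1.05 equiv), THF, −78 °C; then 32, −78 → 0 °C, dark
Reagents that add atoms: none
Why: Wittig reaction of an allylic trialkylphosphonium ylide; tributyl substitution favours the E alkene at the new C11=C12 bond, and the charge of the ylide sits mainly on C11, so the C9=C10 geometry should survive at low temperature. The phosphonium CH2 is far more acidic than the C3 hydroxyl, so one equivalent of base suffices and the ester of 32 is not attacked.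

Step 21
Reactants: 34 ethyl (2E,4E,6E,8E,10E,12Z)-13-[(2S,6S,7aR)-6-hydroxy-4,4,7a-trimethyl-2,4,5,6,7,7a-hexahydro-1-benzofuran-2-yl]-4,9-dimethyltetradeca-2,4,6,8,10,12-hexaenoate
Product: 35 (2E,4E,6E,8E,10E,12Z)-13-[(2S,6S,7aR)-6-hydroxy-4,4,7a-trimethyl-2,4,5,6,7,7a-hexahydro-1-benzofuran-2-yl]-4,9-dimethyltetradeca-2,4,6,8,10,12-hexaen-1-ol
Conditions: i-Bu2AlH, CH2Cl2, −78 °C; aq. KNaC4H4O6; argon, dark
Reagents that add atoms: none
Why: 1,2-Reduction of a conjugated ester by i-Bu2AlH gives the allylic alcohol without touching the polyene; the neutral tartrate work-up and exclusion of light and air protect the C8–O bond and the alkene geometries.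

## Compound list

1 | ethynyltri(propan-2-yl)silane [(triisopropylsilyl)acetylene] | C#C[Si](C(C)C)(C(C)C)C(C)C | starting material
2 | lithium (triisopropylsilyl)acetylide (formed in the flask) | [Li]C#C[Si](C(C)C)(C(C)C)C(C)C | intermediate
3 | 3-(triisopropylsilyl)prop-2-ynoic acid | OC(=O)C#C[Si](C(C)C)(C(C)C)C(C)C | intermediate
4 | ethyl potassium malonate | CCOC(=O)CC(=O)[O-].[K+] | starting material
5 | 3-(triisopropylsilyl)prop-2-ynoyl chloride (formed in the flask) | ClC(=O)C#C[Si](C(C)C)(C(C)C)C(C)C | intermediate
6 | 2-(ethoxycarbonyl)-3-oxo-5-(triisopropylsilyl)pent-4-ynoic acid, acylmalonate half-ester (formed in the flask) | CCOC(=O)C(C(=O)O)C(=O)C#C[Si](C(C)C)(C(C)C)C(C)C | intermediate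
7 | ethyl 3-oxo-5-(triisopropylsilyl)pent-4-ynoate | CCOC(=O)CC(=O)C#C[Si](C(C)C)(C(C)C)C(C)C | intermediate
8 | ethyl (3S)-3-hydroxy-5-(triisopropylsilyl)pent-4-ynoate | CCOC(=O)C[C@H](O)C#C[Si](C(C)C)(C(C)C)C(C)C | intermediate
9 | ethyl (3S)-3-(prop-2-en-1-yloxy)-5-(triisopropylsilyl)pent-4-ynoate | CCOC(=O)C[C@H](OCC=C)C#C[Si](C(C)C)(C(C)C)C(C)C | intermediate
10 | (3S)-3-(prop-2-en-1-yloxy)-5-(triisopropylsilyl)pent-4-ynoic acid | OC(=O)C[C@H](OCC=C)C#C[Si](C(C)C)(C(C)C)C(C)C | intermediate
11 | (3S)-3-(prop-2-en-1-yloxy)-5-(triisopropylsilyl)pent-4-ynoyl chloride (formed in the flask) | ClC(=O)C[C@H](OCC=C)C#C[Si](C(C)C)(C(C)C)C(C)C | intermediate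
12 | (5S)-2-diazo-5-(prop-2-en-1-yloxy)-7-(triisopropylsilyl)hept-6-yn-3-one | CC(=[N+]=[N-])C(=O)C[C@H](OCC=C)C#C[Si](C(C)C)(C(C)C)C(C)C | intermediate
13 | copper carbenoid of 12 at C2 (acetylacetonate ligand on copper not drawn; formed in the flask) | CC(=[Cu])C(=O)C[C@H](OCC=C)C#C[Si](C(C)C)(C(C)C)C(C)C | intermediate
14 | (5S)-2-methyl-3-oxo-1-(prop-2-en-1-yl)-5-[(triisopropylsilyl)ethynyl]oxolan-1-ium-2-ide, oxonium ylide with the allyl group on oxygen trans to the alkynyl group (formed in the flask) | C[C-]1C(=O)C[C@@H](C#C[Si](C(C)C)(C(C)C)C(C)C)[O+]1CC=C | intermediate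
15 | (2R,5S)-2-methyl-2-(prop-2-en-1-yl)-5-[(triisopropylsilyl)ethynyl]oxolan-3-one | CC(C)[Si](C(C)C)(C(C)C)C#C[C@@H]1CC(=O)[C@@](C)(CC=C)O1 | intermediate
16 | (2R,5S)-2-methyl-3-(2-methylbut-3-en-2-yl)-2-(prop-2-en-1-yl)-5-[(triisopropylsilyl)ethynyl]oxolan-3-ol (both C3 epimers) | CC(C)[Si](C(C)C)(C(C)C)C#C[C@@H]1CC(O)(C(C)(C)C=C)[C@@](C)(CC=C)O1 | intermediate
17 | (2R,5S)-2-methyl-3-(2-methylbut-3-en-2-yl)-2-(prop-2-en-1-yl)-5-[(triisopropylsilyl)ethynyl]-2,5-dihydrofuran | CC(C)[Si](C(C)C)(C(C)C)C#C[C@@H]1C=C(C(C)(C)C=C)[C@@](C)(CC=C)O1 | intermediate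
18 | (2S,7aR)-4,4,7a-trimethyl-2-[(triisopropylsilyl)ethynyl]-2,4,7,7a-tetrahydro-1-benzofuran | CC(C)[Si](C(C)C)(C(C)C)C#C[C@@H]1C=C2C(C)(C)C=CC[C@@]2(C)O1 | intermediate
19 | (2S,7aR)-2-ethynyl-4,4,7a-trimethyl-2,4,7,7a-tetrahydro-1-benzofuran | C#C[C@@H]1C=C2C(C)(C)C=CC[C@@]2(C)O1 | intermediate
20 | lithium acetylide of 19 (formed in the flask) | [Li]C#C[C@@H]1C=C2C(C)(C)C=CC[C@@]2(C)O1 | intermediate
21 | methyl 3-[(2S,7aR)-4,4,7a-trimethyl-2,4,7,7a-tetrahydro-1-benzofuran-2-yl]prop-2-ynoate | COC(=O)C#C[C@@H]1C=C2C(C)(C)C=CC[C@@]2(C)O1 | intermediate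
22 | lithium alkenyl(methyl)cuprate from syn-addition to 21, copper on C10 cis to the new C9 methyl (formed in the flask) | C/C(=C(/C(=O)OC)[Cu-]C)[C@@H]1C=C2C(C)(C)C=CC[C@@]2(C)O1.[Li+] | intermediate
23 | methyl (2Z)-3-[(2S,7aR)-4,4,7a-trimethyl-2,4,7,7a-tetrahydro-1-benzofuran-2-yl]but-2-enoate | C/C(=C/C(=O)OC)[C@@H]1C=C2C(C)(C)C=CC[C@@]2(C)O1 | intermediate
24 | B-alkyl-9-borabicyclo[3.3.1]nonane with boron on C6 of the benzofuran, i.e. C3 (formed in the flask) | C/C(=C/C(=O)OC)[C@@H]1C=C2C(C)(C)CC(B3C4CCCC3CCC4)C[C@@]2(C)O1 | intermediate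
25 | methyl (2Z)-3-[(2S,7aR)-6-hydroxy-4,4,7a-trimethyl-2,4,5,6,7,7a-hexahydro-1-benzofuran-2-yl]but-2-enoate (mixture of C6 epimers) | C/C(=C/C(=O)OC)[C@@H]1C=C2C(C)(C)CC(O)C[C@@]2(C)O1 | intermediate
26 | methyl (2Z)-3-[(2S,7aR)-4,4,7a-trimethyl-6-oxo-2,4,5,6,7,7a-hexahydro-1-benzofuran-2-yl]but-2-enoate | C/C(=C/C(=O)OC)[C@@H]1C=C2C(C)(C)CC(=O)C[C@@]2(C)O1 | intermediate
27 | methyl (2Z)-3-[(2S,6S,7aR)-6-hydroxy-4,4,7a-trimethyl-2,4,5,6,7,7a-hexahydro-1-benzofuran-2-yl]but-2-enoate (formed in the flask) | C/C(=C/C(=O)OC)[C@@H]1C=C2C(C)(C)C[C@H](O)C[C@@]2(C)O1 | intermediate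
28 | (2S,6S,7aR)-2-[(2Z)-4-hydroxybut-2-en-2-yl]-4,4,7a-trimethyl-2,4,5,6,7,7a-hexahydro-1-benzofuran-6-ol | C/C(=C/CO)[C@@H]1C=C2C(C)(C)C[C@H](O)C[C@@]2(C)O1 | intermediate
29 | (2S,6S,7aR)-2-[(2Z)-4-bromobut-2-en-2-yl]-4,4,7a-trimethyl-2,4,5,6,7,7a-hexahydro-1-benzofuran-6-ol | C/C(=C/CBr)[C@@H]1C=C2C(C)(C)C[C@H](O)C[C@@]2(C)O1 | intermediate
30 | tributyl{(2Z)-3-[(2S,6S,7aR)-6-hydroxy-4,4,7a-trimethyl-2,4,5,6,7,7a-hexahydro-1-benzofuran-2-yl]but-2-en-1-yl}phosphonium bromide | C/C(=C/C[P+](CCCC)(CCCC)CCCC)[C@@H]1C=C2C(C)(C)C[C@H](O)C[C@@]2(C)O1.[Br-] | intermediate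
31 | (2E,4E,6E)-2,7-dimethylocta-2,4,6-trienedial | O=C/C(C)=C/C=C/C=C(C)/C=O | starting material
32 | ethyl (2E,4E,6E,8E)-4,9-dimethyl-10-oxodeca-2,4,6,8-tetraenoate | CCOC(=O)/C=C/C(C)=C/C=C/C=C(C)/C=O | intermediate
33 | tributyl{(2Z)-3-[(2S,6S,7aR)-6-hydroxy-4,4,7a-trimethyl-2,4,5,6,7,7a-hexahydro-1-benzofuran-2-yl]but-2-en-1-ylidene}-λ5-phosphane, ylide of 30 (formed in the flask) | C/C(=C/C=P(CCCC)(CCCC)CCCC)[C@@H]1C=C2C(C)(C)C[C@H](O)C[C@@]2(C)O1 | intermediate
34 | ethyl (2E,4E,6E,8E,10E,12Z)-13-[(2S,6S,7aR)-6-hydroxy-4,4,7a-trimethyl-2,4,5,6,7,7a-hexahydro-1-benzofuran-2-yl]-4,9-dimethyltetradeca-2,4,6,8,10,12-hexaenoate | C/C(=C/C=C/C(C)=C/C=C/C=C(C)/C=C/C(=O)OCC)[C@@H]1C=C2C(C)(C)C[C@H](O)C[C@@]2(C)O1 | intermediate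
35 | (2E,4E,6E,8E,10E,12Z)-13-[(2S,6S,7aR)-6-hydroxy-4,4,7a-trimethyl-2,4,5,6,7,7a-hexahydro-1-benzofuran-2-yl]-4,9-dimethyltetradeca-2,4,6,8,10,12-hexaen-1-ol (CNP0263491.3) | C/C(=C/C=C/C(C)=C/C=C/C=C(C)/C=C/CO)[C@@H]1C=C2C(C)(C)C[C@H](O)C[C@@]2(C)O1 | target

## Step count and least certain steps

Total: 21 steps. Longest linear sequence: 20 steps (steps 1 to 18, 20 and 21, from 1); step 19 is a one-step branch from 31.

**Step 7 (key step).** Three processes may compete with the intended path. The first is 1,2-hydride shift from the C5 methyl group in the carbenoid, which competes with capture by oxygen because alkyl-substituted carbenoids are prone to it. The second is carbenoid addition to the alkyne, which like ylide formation closes a five-membered ring. The third is weak facial discrimination at the oxonium oxygen, since an alkynyl group is slender, which would erode the C5 selectivity. The fallback forms C5–O1 by O–H insertion of a carbenoid that has no β-hydrogen and forms C4–C5 by palladium-catalysed allylation. It sets out from 8. A crossed Claisen condensation with the lithium enolate of allyl acetate should give the δ-hydroxy β-keto allyl ester F1. Diazo transfer (4-acetamidobenzenesulfonyl azide, Et3N) should give the diazo keto ester F2. Rh2(OAc)4-catalysed intramolecular O–H insertion should close the ring to the oxolanone ester F3. C-Methylation (MeI, K2CO3) should give the methylated keto ester F4. Decarboxylative allylation with Pd(PPh3)4 (zerovalent palladium; a Tsuji allylation) should then deliver the allyl group to the enolate face away from the alkynyl group. The fallback comes back to the route at 15.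

**Step 9 (with step 8).** Ionisation at C6 in place of concerted elimination would let a methyl or allyl group shift from C1 or C5. The carbinol, placed between two quaternary carbons, may also resist O-activation or revert to ketone by loss of the prenyl group. The fallback changes the order and the type of elimination. It sets out from 16: ring-closing metathesis with the same ruthenium catalyst is carried out first to give the bicyclic tertiary alcohol F5. This conformationally fixed carbinol is then dehydrated by thermal syn-elimination with the Burgess reagent (methyl N-(triethylammoniosulfonyl)carbamate, toluene, 70 °C), which uses the cis hydrogen on C7 and needs no free cation. The fallback comes back at 18.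

**Step 14.** Hydroboration of a cyclohexene next to a quaternary carbon by 9-BBN is slow and needs heat, so reduction of the ester, attack at C6=C7 or incomplete regiocontrol between C2 and C3 may intervene. The fallback replaces hydroboration by epoxidation and radical opening. It sets out from 23: buffered m-chloroperbenzoic acid should epoxidise the only unhindered, electron-rich alkene to give the 2,3-epoxide F6. Cp2TiCl (trivalent titanium, made from Cp2TiCl2 and Zn) with 1,4-cyclohexadiene should then open it reductively by homolysis of the C–O bond at the more hindered C2, leaving oxygen on C3. The fallback comes back at 25 and continues with step 15.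

**Step 20.** Loss of E selectivity at C11=C12, Z to E isomerisation at C9=C10 through the delocalised allylic ylide, or ring opening by vinylogous β-elimination of O1 from the ylide would each give isomers that are hard to separate from a sensitive polyene. The fallback reverses the polarity of the coupling.
- From 28, MnO2 should oxidise only the allylic alcohol to the (Z)-enal F7.
- From 32, NaBH4 should reduce the aldehyde to the hydroxy ester F8, PBr3 should give the bromo ester F9, and an Arbuzov reaction with P(OEt)3 should give the phosphonate ester F10.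
- A Horner–Wadsworth–Emmons reaction of F10 (NaN(SiMe3)2, THF, −78 °C) with F7 is E-selective and places no carbanion next to C9=C10.
- The fallback comes back at 34; its own risk is scrambling at C13=C14 in the phosphonate anion.

**Step 6.** Dehydrochlorination of the acid chloride to a ketene by the basic diazoalkane, or sluggish acylation of the more hindered diazoethane, would lower conversion, and the reagent limits scale. The fallback is a diazo transfer. It sets out from 9: MeNHOMe·HCl with i-PrMgCl should give the Weinreb amide F11, and EtMgBr the ethyl ketone F12. Enolisation on the less hindered ethyl side with LiN(SiMe3)2 and trapping with CF3CO2CH2CF3 should give the trifluoroacetyl diketone F13. Methanesulfonyl azide with Et3N then transfers the diazo group with loss of the trifluoroacetyl group. The fallback comes back at 12.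

## Further compounds

F1 | step 7 | allyl (5S)-5-hydroxy-3-oxo-7-(triisopropylsilyl)hept-6-ynoate | C=CCOC(=O)CC(=O)C[C@H](O)C#C[Si](C(C)C)(C(C)C)C(C)C
F2 | step 7 | allyl (5S)-2-diazo-5-hydroxy-3-oxo-7-(triisopropylsilyl)hept-6-ynoate | C=CCOC(=O)C(=[N+]=[N-])C(=O)C[C@H](O)C#C[Si](C(C)C)(C(C)C)C(C)C
F3 | step 7 | allyl (5S)-3-oxo-5-[(triisopropylsilyl)ethynyl]oxolane-2-carboxylate (C2 epimers) | C=CCOC(=O)C1O[C@H](C#C[Si](C(C)C)(C(C)C)C(C)C)CC1=O
F4 | step 7 | allyl (5S)-2-methyl-3-oxo-5-[(triisopropylsilyl)ethynyl]oxolane-2-carboxylate (C2 epimers) | C=CCOC(=O)C1(C)O[C@H](C#C[Si](C(C)C)(C(C)C)C(C)C)CC1=O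
F5 | step 9 | (2S,7aR)-4,4,7a-trimethyl-2-[(triisopropylsilyl)ethynyl]-2,3,7,7a-tetrahydro-1-benzofuran-3a(4H)-ol (C3a epimers) | CC(C)[Si](C(C)C)(C(C)C)C#C[C@@H]1CC2(O)C(C)(C)C=CC[C@@]2(C)O1
F6 | step 14 | methyl (2Z)-3-[(2S,7aR)-5,6-epoxy-4,4,7a-trimethyl-2,4,5,6,7,7a-hexahydro-1-benzofuran-2-yl]but-2-enoate | C/C(=C/C(=O)OC)[C@@H]1C=C2C(C)(C)C3OC3C[C@@]2(C)O1
F7 | step 20 | (2Z)-3-[(2S,6S,7aR)-6-hydroxy-4,4,7a-trimethyl-2,4,5,6,7,7a-hexahydro-1-benzofuran-2-yl]but-2-enal | C/C(=C/C=O)[C@@H]1C=C2C(C)(C)C[C@H](O)C[C@@]2(C)O1
F8 | step 20 | ethyl (2E,4E,6E,8E)-10-hydroxy-4,9-dimethyldeca-2,4,6,8-tetraenoate | CCOC(=O)/C=C/C(C)=C/C=C/C=C(C)/CO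
F9 | step 20 | ethyl (2E,4E,6E,8E)-10-bromo-4,9-dimethyldeca-2,4,6,8-tetraenoate | CCOC(=O)/C=C/C(C)=C/C=C/C=C(C)/CBr
F10 | step 20 | ethyl (2E,4E,6E,8E)-10-(diethoxyphosphoryl)-4,9-dimethyldeca-2,4,6,8-tetraenoate | CCOC(=O)/C=C/C(C)=C/C=C/C=C(C)/CP(=O)(OCC)OCC
F11 | step 6 | (3S)-N-methoxy-N-methyl-3-(prop-2-en-1-yloxy)-5-(triisopropylsilyl)pent-4-ynamide | CON(C)C(=O)C[C@H](OCC=C)C#C[Si](C(C)C)(C(C)C)C(C)C
F12 | step 6 | (5S)-5-(prop-2-en-1-yloxy)-7-(triisopropylsilyl)hept-6-yn-3-one | CCC(=O)C[C@H](OCC=C)C#C[Si](C(C)C)(C(C)C)C(C)C
F13 | step 6 | (6S)-1,1,1-trifluoro-3-methyl-6-(prop-2-en-1-yloxy)-8-(triisopropylsilyl)oct-7-yne-2,4-dione (C3 epimers) | CC(C(=O)C(F)(F)F)C(=O)C[C@H](OCC=C)C#C[Si](C(C)C)(C(C)C)C(C)C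
A1 | alternative 1 | (2S,6R,7aR)-2-[(2Z)-4-(tert-butyldiphenylsilyloxy)but-2-en-2-yl]-4,4,7a-trimethyl-6-(triethylsilyloxy)-2,4,5,6,7,7a-hexahydro-1-benzofuran | C/C(=C/CO[Si](c1ccccc1)(c1ccccc1)C(C)(C)C)[C@@H]1C=C2C(C)(C)C[C@@H](O[Si](CC)(CC)CC)C[C@@]2(C)O1
A2 | alternative 1 | (4E,6S,7Z)-9-(tert-butyldiphenylsilyloxy)-3,3,7-trimethyl-4-(prop-1-en-2-yl)-6-(triethylsilyloxy)nona-4,7-dienal | C/C(=C/CO[Si](c1ccccc1)(c1ccccc1)C(C)(C)C)[C@@H](O[Si](CC)(CC)CC)/C=C(/C(C)(C)CC=O)C(C)=C
A3 | alternative 2 | ethyl (2Z)-3-[(2S,6S,7aR)-6-(tert-butyldimethylsilyloxy)-4,4,7a-trimethyl-2,4,5,6,7,7a-hexahydro-1-benzofuran-2-yl]but-2-enoate | C/C(=C/C(=O)OCC)[C@@H]1C=C2C(C)(C)C[C@H](O[Si](C)(C)C(C)(C)C)C[C@@]2(C)O1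
A4 | alternative 2 | ethyl (2Z,4E)-5-[(4R)-4-(tert-butyldimethylsilyloxy)-2,6,6-trimethylcyclohex-1-en-1-yl]-3-methylpenta-2,4-dienoate | CCOC(=O)/C=C(/C)\C=C\C1=C(C)C[C@@H](O[Si](C)(C)C(C)(C)C)CC1(C)C
A5 | alternative 3 | (2S,6S,7aR)-6-(tert-butyldimethylsilyloxy)-2-[(2Z)-4-(tert-butyldimethylsilyloxy)but-2-en-2-yl]-4,4,7a-trimethyl-2,4,5,6,7,7a-hexahydro-1-benzofuran | C/C(=C/CO[Si](C)(C)C(C)(C)C)[C@@H]1C=C2C(C)(C)C[C@H](O[Si](C)(C)C(C)(C)C)C[C@@]2(C)O1
A6 | alternative 3 | (2R,4S)-4-(tert-butyldimethylsilyloxy)-1-[(3Z)-5-(tert-butyldimethylsilyloxy)-3-methylpent-3-en-1-yn-1-yl]-2,6,6-trimethylcyclohexane-1,2-diol (C1 configuration open) | C/C(=C/CO[Si](C)(C)C(C)(C)C)C#CC1(O)C(C)(C)C[C@H](O[Si](C)(C)C(C)(C)C)C[C@@]1(C)O
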